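**Retrosynthetic overview**

1. 28 ⇐ 27 (fluoride removes all silicon groups) ⇐ 24 + 26 (Z-selective Still–Gennari olefination builds the acetoxy-angelate on the C6 oxygen) ⇐ diol 20.
2. 20 ⇐ acyclic boronate 16 in one thermal operation: a Claisen rearrangement of the allyl 1,3-dienyl ether makes ring bond C3–C4; the aldehyde it frees is allylated by the tethered 2-(alkoxycarbonyl)allylboron, which makes ring bond C1–C2 and closes the cyclohexane, the only ring.
3. Enabling feature (ring locants of the target name: C1 acrylate, C2 OH, C3 hydroxymethyl-vinyl, C4 methyl/vinyl, C5 CH2, C6 acyloxy): the alkenyl groups on C3 and C4 form a hexa-1,5-diene beside carbinol C2 (Claisen retron); C2(OH)–C1–C(=CH2) is a homoallylic alcohol (allylation retron); the oxygens on C2 and C6 and the acrylate on C1 are all cis, so a boron held on the C6 oxygen can deliver C1 and take up the C2 oxygen.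
4. 16 ⇐ iodide 15 (Negishi) ⇐ ynoate 14 (hydroalumination/iodination) ⇐ aldehyde 10 + propiolate 13 (catalytic asymmetric alkynylation sets the one pre-formed stereocentre, future C6) ⇐ dienyl ether 8 ⇐ allylic alcohol 6 (carboalumination of 5) + ynone 4.

Key step: step 13

Assumption: in step 10 the (S,S)-ProPhenol–zinc catalyst is taken to give the (4R)-carbinol; if its sense on this aliphatic aldehyde is the opposite, the (R,R) ligand is used.

**Route**

Step 1
Reactants: 1 methyl glycolate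
Product: 2 methyl 2-{[tri(propan-2-yl)silyl]oxy}acetate
Conditions: i-Pr3SiCl, imidazole, DMF, 25 °C
Reagents that add atoms: chlorotri(propan-2-yl)silane, CC(C)[Si](Cl)(C(C)C)C(C)C
Why: Silyl ether formation on a primary alcohol; the TIPS group is chosen because it must survive the later selective fluoride cleavage of a primary TBS ether.

Step 2
Reactants: 2 methyl 2-{[tri(propan-2-yl)silyl]oxy}acetate
Product: 3 N-methoxy-N-methyl-2-{[tri(propan-2-yl)silyl]oxy}acetamide
Conditions: MeNH(OMe)·HCl, i-PrMgCl, THF, −20 °C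
Reagents that add atoms: N,O-dimethylhydroxylamine hydrochloride, CNOC.Cl
Why: Ester aminolysis by the magnesium amide (Weinreb amide formation).

Step 3
Reactants: 3 N-methoxy-N-methyl-2-{[tri(propan-2-yl)silyl]oxy}acetamide
Product: 4 1-{[tri(propan-2-yl)silyl]oxy}but-3-yn-2-one
Conditions: HC≡CMgBr, THF, 0 °C; aq. NH4Cl
Reagents that add atoms: ethynylmagnesium bromide, C#C[Mg]Br
Why: Weinreb ketone synthesis; the chelated tetrahedral intermediate prevents over-addition.

Step 4
Reactants: 5 tert-butyl(but-3-yn-1-yloxy)dimethylsilane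
Product: 6 (2E)-5-{[tert-butyl(dimethyl)silyl]oxy}-3-methylpent-2-en-1-ol
Conditions: Me3Al, Cp2ZrCl2 (cat.), CH2Cl2, 0 to 25 °C; then n-BuLi, (CH2O)n, THF, −78 to 25 °C
Reagents that add atoms: trimethylaluminium, C[Al](C)C; formaldehyde (as paraformaldehyde), C=O
Why: Zirconium-catalysed carboalumination of the terminal alkyne (Negishi) adds Me and Al syn, so the E trisubstituted alkene results, and the alkenylalanate traps formaldehyde.

Step 5
Reactants: 6 (2E)-5-{[tert-butyl(dimethyl)silyl]oxy}-3-methylpent-2-en-1-ol, 4 1-{[tri(propan-2-yl)silyl]oxy}but-3-yn-2-one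
Product: 7 (3E)-4-{[(2E)-5-{[tert-butyl(dimethyl)silyl]oxy}-3-methylpent-2-en-1-yl]oxy}-1-{[tri(propan-2-yl)silyl]oxy}but-3-en-2-one
Conditions: PMe3 (10 mol %), CH2Cl2, 0 to 25 °C
Reagents that add atoms: none
Why: Phosphine-catalysed oxa-Michael addition of a primary alcohol to an ynone, which gives the (E)-β-alkoxy enone.

Step 6
Reactants: 7 (3E)-4-{[(2E)-5-{[tert-butyl(dimethyl)silyl]oxy}-3-methylpent-2-en-1-yl]oxy}-1-{[tri(propan-2-yl)silyl]oxy}but-3-en-2-one
Product: 8 tert-butyl(dimethyl){[(3E)-3-methyl-5-{[(1E)-3-({[tri(propan-2-yl)silyl]oxy}methyl)buta-1,3-dien-1-yl]oxy}pent-3-en-1-yl]oxy}silane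
Conditions: Ph3PCH3Br, KN(SiMe3)2, THF, 0 to 25 °C
Reagents that add atoms: methyltriphenylphosphonium bromide, C[P+](c1ccccc1)(c1ccccc1)c1ccccc1.[Br-]
Why: Wittig methylenation of the vinylogous ester carbonyl gives the 1-alkoxy-1,3-diene with the enol ether geometry unchanged.

Step 7
Reactants: 8 tert-butyl(dimethyl){[(3E)-3-methyl-5-{[(1E)-3-({[tri(propan-2-yl)silyl]oxy}methyl)buta-1,3-dien-1-yl]oxy}pent-3-en-1-yl]oxy}silane
Product: 9 (3E)-3-methyl-5-{[(1E)-3-({[tri(propan-2-yl)silyl]oxy}methyl)buta-1,3-dien-1-yl]oxy}pent-3-en-1-ol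
Conditions: TBAF (1.05 equiv), THF, 0 °C
Reagents that add atoms: none
Why: Selective desilylation: fluoride cleaves the primary TBS ether faster than the bulkier TIPS ether, and the acid-free conditions spare the dienyl ether.

Step 8
Reactants: 9 (3E)-3-methyl-5-{[(1E)-3-({[tri(propan-2-yl)silyl]oxy}methyl)buta-1,3-dien-1-yl]oxy}pent-3-en-1-ol
Product: 10 (3E)-3-methyl-5-{[(1E)-3-({[tri(propan-2-yl)silyl]oxy}methyl)buta-1,3-dien-1-yl]oxy}pent-3-enal
Conditions: Dess–Martin periodinane, pyridine, CH2Cl2, 0 °C; used at once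
Reagents that add atoms: none
Why: Dess–Martin oxidation under buffered, neutral conditions should give the β,γ-unsaturated aldehyde without shifting the double bond into conjugation.

Step 9
Reactants: 11 prop-2-ynoic acid, 12 2-(trimethylsilyl)ethanol
Product: 13 2-(trimethylsilyl)ethyl prop-2-ynoate
Conditions: DCC, DMAP (cat.), CH2Cl2, 0 °C
Reagents that add atoms: none
Why: Steglich esterification; the 2-(trimethylsilyl)ethyl ester is chosen because fluoride can cleave it at the end beside the other esters.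

Step 10
Reactants: 10 (3E)-3-methyl-5-{[(1E)-3-({[tri(propan-2-yl)silyl]oxy}methyl)buta-1,3-dien-1-yl]oxy}pent-3-enal, 13 2-(trimethylsilyl)ethyl prop-2-ynoate
Product: 14 2-(trimethylsilyl)ethyl (4R,6E)-4-hydroxy-6-methyl-8-{[(1E)-3-({[tri(propan-2-yl)silyl]oxy}methyl)buta-1,3-dien-1-yl]oxy}oct-6-en-2-ynoate
Conditions: (S,S)-ProPhenol (20 mol %), Me2Zn, Ph3PO (cat.), toluene, 0 °C
Reagents that add atoms: none
Why: Zinc–ProPhenol-catalysed enantioselective alkynylation of the aldehyde; the carbinol centre (future ring C6) is set as R by the catalyst.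

Step 11
Reactants: 14 2-(trimethylsilyl)ethyl (4R,6E)-4-hydroxy-6-methyl-8-{[(1E)-3-({[tri(propan-2-yl)silyl]oxy}methyl)buta-1,3-dien-1-yl]oxy}oct-6-en-2-ynoate
Product: 15 2-(trimethylsilyl)ethyl (2Z,4R,6E)-4-hydroxy-2-iodo-6-methyl-8-{[(1E)-3-({[tri(propan-2-yl)silyl]oxy}methyl)buta-1,3-dien-1-yl]oxy}octa-2,6-dienoate
Conditions: NaAlH2(OCH2CH2OCH3)2 (Red-Al), THF, −78 °C; then I2, −78 °C
Reagents that add atoms: iodine, II
Why: Hydroxyl-directed trans-hydroalumination of the γ-hydroxy ynoate places aluminium on the α-carbon cis to the carbinol, and iodinolysis with retention gives the (Z)-2-iodo enoate.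

Step 12
Reactants: 15 2-(trimethylsilyl)ethyl (2Z,4R,6E)-4-hydroxy-2-iodo-6-methyl-8-{[(1E)-3-({[tri(propan-2-yl)silyl]oxy}methyl)buta-1,3-dien-1-yl]oxy}octa-2,6-dienoate
Product: 16 2-(trimethylsilyl)ethyl (2E,4R,6E)-4-hydroxy-6-methyl-2-[(4,4,5,5-tetramethyl-1,3,2-dioxaborolan-2-yl)methyl]-8-{[(1E)-3-({[tri(propan-2-yl)silyl]oxy}methyl)buta-1,3-dien-1-yl]oxy}octa-2,6-dienoate
Conditions: ICH2Bpin, Zn dust, THF (gives IZnCH2Bpin); then Pd(PPh3)4 (5 mol %), THF, 25 °C
Reagents that add atoms: 2-(iodomethyl)-4,4,5,5-tetramethyl-1,3,2-dioxaborolane, ICB1OC(C)(C)C(C)(C)O1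
Why: Negishi coupling (zerovalent palladium) of the alkenyl iodide with the borylmethylzinc reagent proceeds with retention, so the CH2B group stays cis to the carbinol carbon.

Step 13
Reactants: 16 2-(trimethylsilyl)ethyl (2E,4R,6E)-4-hydroxy-6-methyl-2-[(4,4,5,5-tetramethyl-1,3,2-dioxaborolan-2-yl)methyl]-8-{[(1E)-3-({[tri(propan-2-yl)silyl]oxy}methyl)buta-1,3-dien-1-yl]oxy}octa-2,6-dienoate
Product: 20 2-(trimethylsilyl)ethyl 2-[(1R,2S,3R,4R,6R)-4-ethenyl-2,6-dihydroxy-4-methyl-3-(3-{[tri(propan-2-yl)silyl]oxy}prop-1-en-2-yl)cyclohexyl]prop-2-enoate, via Claisen aldehyde 17 (not isolated), via oxaborinine aldehyde 18 (not isolated), via bridged borate 19 (not isolated)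
Conditions: toluene (0.01 M), BHT (trace), 115 °C, sealed; then H2O, 25 °C
Reagents that add atoms: none
Why: Proposed new method: heating lets the allyl 1,3-dienyl ether of 16 undergo the [3,3] Claisen shift, which makes ring bond C3–C4 and frees the C2 aldehyde (17); the free hydroxyl on the future C6 opens the pinacol ester reversibly to the six-membered 1,2-oxaborinine 18, whose boron binds the new aldehyde oxygen and hands over the allyl group through its γ-carbon, making ring bond C1–C2 and the bridged borate 19. The closest known reaction types are the Claisen rearrangement of allyl dienyl ethers (the first half of the Claisen–Cope route to citral-type aldehydes) and the allylboration of aldehydes by 2-alkoxycarbonyl allylboronates, also in its intramolecular form; new are the tandem and the boron tethered to the neighbouring oxygen. The cyclohexane closes in the allylboration by attack of the allylic γ-carbon (C1) on the aldehyde carbon (C2), a six-membered ring closure that is exo at the carbonyl and moves the double bond to the exocyclic acrylate position, inside a boat-like bicyclo[2.2.2] array of B, the C6 oxygen, C6, C1, the acrylate carbon, the CH2B carbon, C2 and its oxygen. C3 and C4 come from the chair [3,3] transition state with both double bonds E, which places the side chain on C3 and the new vinyl on C4 cis, while C1 and C2 are set by C6, because boron is tied to the C6 oxygen and to the CH2 carbon and so puts the new hydroxyl and the acrylate on the face of the C6 oxygen (all-cis C2, C1, C6). The remote C6 centre cannot steer the face of the sigmatropic shift, so both C3/C4 pairs are to be expected: the one that closes with the C3 side chain equatorial gives 20, the other gives a diastereomer that is removed by chromatography. The step needs the boron trap to outrun the known Cope isomerisation of the aldehyde and the open transition state of the pinacol ester; the intramolecular, unhindered cyclic boronate 18 secures both.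

Step 14
Reactants: 21 ethyl 2-[bis(2,2,2-trifluoroethoxy)phosphoryl]propanoate
Product: 22 2-[bis(2,2,2-trifluoroethoxy)phosphoryl]propanoic acid
Conditions: LiOH·H2O (1.0 equiv), THF/H2O, 0 °C; then 1 M HCl
Reagents that add atoms: lithium hydroxide, [Li+].[OH-]
Why: Saponification of the carboxylic ester at low temperature, which should be faster than cleavage of the trifluoroethyl phosphonate esters.

Step 15
Reactants: 20 2-(trimethylsilyl)ethyl 2-[(1R,2S,3R,4R,6R)-4-ethenyl-2,6-dihydroxy-4-methyl-3-(3-{[tri(propan-2-yl)silyl]oxy}prop-1-en-2-yl)cyclohexyl]prop-2-enoate, 22 2-[bis(2,2,2-trifluoroethoxy)phosphoryl]propanoic acid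
Product: 23 2-(trimethylsilyl)ethyl 2-[(1S,2S,3R,4R,6R)-6-({2-[bis(2,2,2-trifluoroethoxy)phosphoryl]propanoyl}oxy)-4-ethenyl-2-hydroxy-4-methyl-3-(3-{[tri(propan-2-yl)silyl]oxy}prop-1-en-2-yl)cyclohexyl]prop-2-enoate (both epimers at the phosphonate carbon)
Conditions: DCC, DMAP (cat.), CH2Cl2, −20 to 0 °C
Reagents that add atoms: none
Why: Steglich esterification, expected at the less hindered hydroxyl on C6 (flanked by the ring CH2) rather than the one on C2 (flanked by two branched ring carbons).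

Step 16
Reactants: 23 2-(trimethylsilyl)ethyl 2-[(1S,2S,3R,4R,6R)-6-({2-[bis(2,2,2-trifluoroethoxy)phosphoryl]propanoyl}oxy)-4-ethenyl-2-hydroxy-4-methyl-3-(3-{[tri(propan-2-yl)silyl]oxy}prop-1-en-2-yl)cyclohexyl]prop-2-enoate
Product: 24 2-(trimethylsilyl)ethyl 2-[(1R,2S,3R,4R,6R)-6-({2-[bis(2,2,2-trifluoroethoxy)phosphoryl]propanoyl}oxy)-4-ethenyl-4-methyl-2-[(triethylsilyl)oxy]-3-(3-{[tri(propan-2-yl)silyl]oxy}prop-1-en-2-yl)cyclohexyl]prop-2-enoate
Conditions: Et3SiOTf, 2,6-lutidine, CH2Cl2, −78 °C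
Reagents that add atoms: triethylsilyl trifluoromethanesulfonate, CC[Si](CC)(CC)OS(=O)(=O)C(F)(F)F
Why: Silylation of the remaining secondary hydroxyl, which blocks acyl migration between the cis-1,3 oxygens under the basic conditions of the olefination.

Step 17
Reactants: 25 (2Z)-but-2-ene-1,4-diyl diacetate
Product: 26 2-oxoethyl acetate
Conditions: O3, CH2Cl2, −78 °C; then Me2S
Reagents that add atoms: ozone, [O-][O+]=O
Why: Ozonolysis with reductive work-up; the symmetric alkene gives two equivalents of the aldehyde.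

Step 18
Reactants: 24 2-(trimethylsilyl)ethyl 2-[(1R,2S,3R,4R,6R)-6-({2-[bis(2,2,2-trifluoroethoxy)phosphoryl]propanoyl}oxy)-4-ethenyl-4-methyl-2-[(triethylsilyl)oxy]-3-(3-{[tri(propan-2-yl)silyl]oxy}prop-1-en-2-yl)cyclohexyl]prop-2-enoate, 26 2-oxoethyl acetate
Product: 27 2-(trimethylsilyl)ethyl 2-[(1R,2S,3R,4R,6R)-6-{[(2Z)-4-(acetyloxy)-2-methylbut-2-enoyl]oxy}-4-ethenyl-4-methyl-2-[(triethylsilyl)oxy]-3-(3-{[tri(propan-2-yl)silyl]oxy}prop-1-en-2-yl)cyclohexyl]prop-2-enoate
Conditions: KN(SiMe3)2, 18-crown-6, THF, −78 °C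
Reagents that add atoms: none
Why: Still–Gennari variant of the Horner–Wadsworth–Emmons olefination; the bis(trifluoroethyl) phosphonate and the dissociated potassium base give the Z trisubstituted enoate.

Step 19
Reactants: 27 2-(trimethylsilyl)ethyl 2-[(1R,2S,3R,4R,6R)-6-{[(2Z)-4-(acetyloxy)-2-methylbut-2-enoyl]oxy}-4-ethenyl-4-methyl-2-[(triethylsilyl)oxy]-3-(3-{[tri(propan-2-yl)silyl]oxy}prop-1-en-2-yl)cyclohexyl]prop-2-enoate
Product: 28 2-[(1S,2S,3R,4R,6R)-6-{[(2Z)-4-(acetyloxy)-2-methylbut-2-enoyl]oxy}-4-ethenyl-2-hydroxy-3-(3-hydroxyprop-1-en-2-yl)-4-methylcyclohexyl]prop-2-enoic acid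
Conditions: TBAF, AcOH (1:1), THF, 0 to 25 °C
Reagents that add atoms: none
Why: Fluoride-mediated global desilylation: both silyl ethers are cleaved and the 2-(trimethylsilyl)ethyl ester fragments by β-elimination, while the acetic acid buffer protects the two carboxylic esters and suppresses acyl migration and lactonisation.

**Compound list**

1 | methyl glycolate | COC(=O)CO | starting material
2 | methyl 2-{[tri(propan-2-yl)silyl]oxy}acetate | COC(=O)CO[Si](C(C)C)(C(C)C)C(C)C | intermediate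
3 | N-methoxy-N-methyl-2-{[tri(propan-2-yl)silyl]oxy}acetamide | CON(C)C(=O)CO[Si](C(C)C)(C(C)C)C(C)C | intermediate
4 | 1-{[tri(propan-2-yl)silyl]oxy}but-3-yn-2-one | C#CC(=O)CO[Si](C(C)C)(C(C)C)C(C)C | intermediate
5 | tert-butyl(but-3-yn-1-yloxy)dimethylsilane | C#CCCO[Si](C)(C)C(C)(C)C | starting material
6 | (2E)-5-{[tert-butyl(dimethyl)silyl]oxy}-3-methylpent-2-en-1-ol | OC/C=C(\C)CCO[Si](C)(C)C(C)(C)C | intermediate
7 | (3E)-4-{[(2E)-5-{[tert-butyl(dimethyl)silyl]oxy}-3-methylpent-2-en-1-yl]oxy}-1-{[tri(propan-2-yl)silyl]oxy}but-3-en-2-one | O=C(CO[Si](C(C)C)(C(C)C)C(C)C)/C=C/OC/C=C(\C)CCO[Si](C)(C)C(C)(C)C | intermediate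
8 | tert-butyl(dimethyl){[(3E)-3-methyl-5-{[(1E)-3-({[tri(propan-2-yl)silyl]oxy}methyl)buta-1,3-dien-1-yl]oxy}pent-3-en-1-yl]oxy}silane | C=C(CO[Si](C(C)C)(C(C)C)C(C)C)/C=C/OC/C=C(\C)CCO[Si](C)(C)C(C)(C)C | intermediate
9 | (3E)-3-methyl-5-{[(1E)-3-({[tri(propan-2-yl)silyl]oxy}methyl)buta-1,3-dien-1-yl]oxy}pent-3-en-1-ol | C=C(CO[Si](C(C)C)(C(C)C)C(C)C)/C=C/OC/C=C(\C)CCO | intermediate
10 | (3E)-3-methyl-5-{[(1E)-3-({[tri(propan-2-yl)silyl]oxy}methyl)buta-1,3-dien-1-yl]oxy}pent-3-enal | C=C(CO[Si](C(C)C)(C(C)C)C(C)C)/C=C/OC/C=C(\C)CC=O | intermediate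
11 | prop-2-ynoic acid | C#CC(=O)O | starting material
12 | 2-(trimethylsilyl)ethanol | C[Si](C)(C)CCO | starting material
13 | 2-(trimethylsilyl)ethyl prop-2-ynoate | C#CC(=O)OCC[Si](C)(C)C | intermediate
14 | 2-(trimethylsilyl)ethyl (4R,6E)-4-hydroxy-6-methyl-8-{[(1E)-3-({[tri(propan-2-yl)silyl]oxy}methyl)buta-1,3-dien-1-yl]oxy}oct-6-en-2-ynoate | C[Si](C)(C)CCOC(=O)C#C[C@H](O)C/C(C)=C/CO/C=C/C(=C)CO[Si](C(C)C)(C(C)C)C(C)C | intermediate
15 | 2-(trimethylsilyl)ethyl (2Z,4R,6E)-4-hydroxy-2-iodo-6-methyl-8-{[(1E)-3-({[tri(propan-2-yl)silyl]oxy}methyl)buta-1,3-dien-1-yl]oxy}octa-2,6-dienoate | C[Si](C)(C)CCOC(=O)/C(I)=C/[C@H](O)C/C(C)=C/CO/C=C/C(=C)CO[Si](C(C)C)(C(C)C)C(C)C | intermediate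
16 | 2-(trimethylsilyl)ethyl (2E,4R,6E)-4-hydroxy-6-methyl-2-[(4,4,5,5-tetramethyl-1,3,2-dioxaborolan-2-yl)methyl]-8-{[(1E)-3-({[tri(propan-2-yl)silyl]oxy}methyl)buta-1,3-dien-1-yl]oxy}octa-2,6-dienoate | C[Si](C)(C)CCOC(=O)/C(CB1OC(C)(C)C(C)(C)O1)=C/[C@H](O)C/C(C)=C/CO/C=C/C(=C)CO[Si](C(C)C)(C(C)C)C(C)C | intermediate
17 | Claisen aldehyde: 2-(trimethylsilyl)ethyl (2E,4R,6R,7R)-6-ethenyl-7-formyl-4-hydroxy-6-methyl-2-[(4,4,5,5-tetramethyl-1,3,2-dioxaborolan-2-yl)methyl]-8-({[tri(propan-2-yl)silyl]oxy}methyl)nona-2,8-dienoate | C[Si](C)(C)CCOC(=O)/C(CB1OC(C)(C)C(C)(C)O1)=C/[C@H](O)C[C@](C)(C=C)[C@@H](C=O)C(=C)CO[Si](C(C)C)(C(C)C)C(C)C | intermediate (not isolated)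
18 | oxaborinine aldehyde: 2-(trimethylsilyl)ethyl (6R)-6-[(2R,3R)-2-ethenyl-3-formyl-2-methyl-4-({[tri(propan-2-yl)silyl]oxy}methyl)pent-4-en-1-yl]-2-[(3-hydroxy-2,3-dimethylbutan-2-yl)oxy]-3,6-dihydro-2H-1,2-oxaborinine-4-carboxylate | OC(C)(C)C(C)(C)OB1O[C@H](C[C@](C)(C=C)[C@@H](C=O)C(=C)CO[Si](C(C)C)(C(C)C)C(C)C)C=C(C1)C(=O)OCC[Si](C)(C)C | intermediate (not isolated)
19 | bridged borate: the cyclic borate of 20 that spans the oxygens on ring C2 and C6 (2,4-dioxa-3-borabicyclo[3.3.1]nonane core) and carries the 3-hydroxy-2,3-dimethylbutan-2-yloxy group on boron | C=C[C@@]1(C)C[C@@H](O2)[C@@H](C(=C)C(=O)OCC[Si](C)(C)C)[C@@H](OB2OC(C)(C)C(C)(C)O)[C@H]1C(=C)CO[Si](C(C)C)(C(C)C)C(C)C | intermediate (not isolated)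
20 | 2-(trimethylsilyl)ethyl 2-[(1R,2S,3R,4R,6R)-4-ethenyl-2,6-dihydroxy-4-methyl-3-(3-{[tri(propan-2-yl)silyl]oxy}prop-1-en-2-yl)cyclohexyl]prop-2-enoate | C=C[C@@]1(C)C[C@@H](O)[C@@H](C(=C)C(=O)OCC[Si](C)(C)C)[C@@H](O)[C@H]1C(=C)CO[Si](C(C)C)(C(C)C)C(C)C | intermediate
21 | ethyl 2-[bis(2,2,2-trifluoroethoxy)phosphoryl]propanoate | CCOC(=O)C(C)P(=O)(OCC(F)(F)F)OCC(F)(F)F | starting material
22 | 2-[bis(2,2,2-trifluoroethoxy)phosphoryl]propanoic acid | CC(C(=O)O)P(=O)(OCC(F)(F)F)OCC(F)(F)F | intermediate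
23 | 2-(trimethylsilyl)ethyl 2-[(1S,2S,3R,4R,6R)-6-({2-[bis(2,2,2-trifluoroethoxy)phosphoryl]propanoyl}oxy)-4-ethenyl-2-hydroxy-4-methyl-3-(3-{[tri(propan-2-yl)silyl]oxy}prop-1-en-2-yl)cyclohexyl]prop-2-enoate (both epimers at the phosphonate carbon) | C=C[C@@]1(C)C[C@@H](OC(=O)C(C)P(=O)(OCC(F)(F)F)OCC(F)(F)F)[C@@H](C(=C)C(=O)OCC[Si](C)(C)C)[C@@H](O)[C@H]1C(=C)CO[Si](C(C)C)(C(C)C)C(C)C | intermediate
24 | 2-(trimethylsilyl)ethyl 2-[(1R,2S,3R,4R,6R)-6-({2-[bis(2,2,2-trifluoroethoxy)phosphoryl]propanoyl}oxy)-4-ethenyl-4-methyl-2-[(triethylsilyl)oxy]-3-(3-{[tri(propan-2-yl)silyl]oxy}prop-1-en-2-yl)cyclohexyl]prop-2-enoate | C=C[C@@]1(C)C[C@@H](OC(=O)C(C)P(=O)(OCC(F)(F)F)OCC(F)(F)F)[C@@H](C(=C)C(=O)OCC[Si](C)(C)C)[C@@H](O[Si](CC)(CC)CC)[C@H]1C(=C)CO[Si](C(C)C)(C(C)C)C(C)C | intermediate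
25 | (2Z)-but-2-ene-1,4-diyl diacetate | CC(=O)OC/C=C\COC(C)=O | starting material
26 | 2-oxoethyl acetate | CC(=O)OCC=O | intermediate
27 | 2-(trimethylsilyl)ethyl 2-[(1R,2S,3R,4R,6R)-6-{[(2Z)-4-(acetyloxy)-2-methylbut-2-enoyl]oxy}-4-ethenyl-4-methyl-2-[(triethylsilyl)oxy]-3-(3-{[tri(propan-2-yl)silyl]oxy}prop-1-en-2-yl)cyclohexyl]prop-2-enoate | C=C[C@@]1(C)C[C@@H](OC(=O)/C(C)=C\COC(C)=O)[C@@H](C(=C)C(=O)OCC[Si](C)(C)C)[C@@H](O[Si](CC)(CC)CC)[C@H]1C(=C)CO[Si](C(C)C)(C(C)C)C(C)C | intermediate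
28 | 2-[(1S,2S,3R,4R,6R)-6-{[(2Z)-4-(acetyloxy)-2-methylbut-2-enoyl]oxy}-4-ethenyl-2-hydroxy-3-(3-hydroxyprop-1-en-2-yl)-4-methylcyclohexyl]prop-2-enoic acid | C=C[C@@]1(C)C[C@@H](OC(=O)/C(C)=C\COC(C)=O)[C@@H](C(=C)C(=O)O)[C@@H](O)[C@H]1C(=C)CO | target

**Count and risks**

Total step count: 19. Longest linear sequence: 15 steps (1 → 2 → 3 → 4 → 7 → 8 → 9 → 10 → 14 → 15 → 16 → 20 → 23 → 24 → 27 → 28).

Step 13 is the most likely to fail. The sigmatropic shift has no facial bias from the remote carbinol, so a large part of the material may enter the wrong C3/C4 series. The freed aldehyde may isomerise by the Cope shift to the conjugated dienal before boron traps it. The allylboronate may also suffer under the temperature that the Claisen shift needs, by protodeboronation or by allyl transfer through the open pinacol-ester transition state. The fallback separates the two events with known reactions and sets out from 15. The iodide 15 is heated alone in toluene at 115 °C, so that only the Claisen rearrangement takes place and no boron is present. This gives 2-(trimethylsilyl)ethyl (2Z,4R,6R,7R)-6-ethenyl-7-formyl-4-hydroxy-2-iodo-6-methyl-8-({[tri(propan-2-yl)silyl]oxy}methyl)nona-2,8-dienoate F1. The aldehyde F1 is freed of the other Claisen diastereomer by chromatography at this stage. Negishi coupling of F1 with IZnCH2Bpin (Pd(PPh3)4, THF, 25 °C) then installs the allylboronate beside the aldehyde and comes back to the route at 17. On warming in toluene, 17 should close by intramolecular carbonyl allylboration through 18 and 19, and aqueous work-up should give 20 as in step 13. Control of C1 and C2 by C6 in this closure still rests on the hydroxyl-to-boron exchange.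

Step 15 is second. The two secondary hydroxyls may not be discriminated well, the acyl group may migrate between the cis-1,3 oxygens, and DMAP may induce lactonisation onto the silylethyl ester. The fallback sets out from 20 and uses a tin acetal instead of steric discrimination alone. Bu2SnO (toluene, reflux, water removed) converts 20 into its dibutylstannylene acetal F2, in which tin bridges the oxygens on ring C2 and C6. Acid 22 is turned with oxalyl chloride and catalytic DMF into 2-[bis(2,2,2-trifluoroethoxy)phosphoryl]propanoyl chloride F3. The acetal F2 is acylated with F3 at −20 °C at the more accessible tin-bound oxygen, the one on C6, and this comes back to the route at 23.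

Step 10 is third. The β,γ-unsaturated aldehyde may isomerise into conjugation or enolise under the zinc alkoxide conditions, and the enantiofacial control on an aliphatic aldehyde may be insufficient. The fallback sets out from 10 and moves the stereocontrol to a reduction. The lithium acetylide of 13 (LiN(SiMe3)2, THF, −78 °C) adds to 10 to give the racemic carbinol 2-(trimethylsilyl)ethyl (6E)-4-hydroxy-6-methyl-8-{[(1E)-3-({[tri(propan-2-yl)silyl]oxy}methyl)buta-1,3-dien-1-yl]oxy}oct-6-en-2-ynoate F4. Dess–Martin oxidation of F4 gives the ynone 2-(trimethylsilyl)ethyl (6E)-6-methyl-4-oxo-8-{[(1E)-3-({[tri(propan-2-yl)silyl]oxy}methyl)buta-1,3-dien-1-yl]oxy}oct-6-en-2-ynoate F5. Asymmetric transfer hydrogenation of F5 with RuCl[(R,R)-TsDPEN](p-cymene) in i-PrOH (or the (S,S) catalyst, whichever gives the R carbinol) comes back to the route at 14.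

**Further compounds**

F1 | step 13 | 2-(trimethylsilyl)ethyl (2Z,4R,6R,7R)-6-ethenyl-7-formyl-4-hydroxy-2-iodo-6-methyl-8-({[tri(propan-2-yl)silyl]oxy}methyl)nona-2,8-dienoate | C[Si](C)(C)CCOC(=O)/C(I)=C/[C@H](O)C[C@](C)(C=C)[C@@H](C=O)C(=C)CO[Si](C(C)C)(C(C)C)C(C)C
F2 | step 15 | dibutylstannylene acetal of 20 (tin bridging the oxygens on ring C2 and C6) | C=C[C@@]1(C)C[C@@H](O2)[C@@H](C(=C)C(=O)OCC[Si](C)(C)C)[C@@H](O[Sn]2(CCCC)CCCC)[C@H]1C(=C)CO[Si](C(C)C)(C(C)C)C(C)C
F3 | step 15 | 2-[bis(2,2,2-trifluoroethoxy)phosphoryl]propanoyl chloride | CC(C(=O)Cl)P(=O)(OCC(F)(F)F)OCC(F)(F)F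
F4 | step 10 | racemic 2-(trimethylsilyl)ethyl (6E)-4-hydroxy-6-methyl-8-{[(1E)-3-({[tri(propan-2-yl)silyl]oxy}methyl)buta-1,3-dien-1-yl]oxy}oct-6-en-2-ynoate | C[Si](C)(C)CCOC(=O)C#CC(O)C/C(C)=C/CO/C=C/C(=C)CO[Si](C(C)C)(C(C)C)C(C)C
F5 | step 10 | 2-(trimethylsilyl)ethyl (6E)-6-methyl-4-oxo-8-{[(1E)-3-({[tri(propan-2-yl)silyl]oxy}methyl)buta-1,3-dien-1-yl]oxy}oct-6-en-2-ynoate | C[Si](C)(C)CCOC(=O)C#CC(=O)C/C(C)=C/CO/C=C/C(=C)CO[Si](C(C)C)(C(C)C)C(C)C
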